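**Plan**
1. Cuts (own labels: C1 = aryl-bearing CH, C2 = isopropylidene carbon, C3 = ring CH2, ring A = the hydroxy-formyl benzene ring C3a–C7a with C6–OH and C7–CHO): the indane is opened at C2–C3 and, in the same operation, at C1–aryl; the dioxane is cut at both ring C–O bonds; the allene goes back to an aryl bromide and 2-methylbut-3-yn-2-ol.
2. Enabling feature: C1–C2(=CMe2) is a 1,1-dimethylallyl unit whose central carbon C2 carries the benzylic C3 of ring A. This is the η3-allyl that forms when a C3 benzyl–palladium adds to the central carbon of a 3,3-dimethylallene on C7a. C3 is para to the C6 oxygen (easy ionisation), and the two methyl groups are identical (no alkene geometry to control, allyl faces interconvert).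
3. Forward order: ring A is bought; steps 1–6 give the o-allenyl benzylic carbonate 10; steps 7–10 give the benzodioxane boronate 19 (dioxane ring closed in step 9); step 11 joins both halves and closes the five-membered ring; step 12 frees the phenol.
4. Stereochemistry: the dioxane centre (S) comes from Katsuki–Sharpless epoxidation of prenol with D-(−)-diethyl tartrate and one SN2 inversion in step 9; C1 (S) comes from the chiral ligand in step 11, and the wrong C1 epimer would be a diastereomer.

Key step: step 11

Remark: the sense of induction in step 11 cannot be predicted with confidence, so the SEGPHOS enantiomer that furnishes the drawn configuration in a test run is the one used; catalyst-bound organopalladium species are treated as mechanism and are not numbered.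

**Route**

Step 1
Reactants: 1 2-bromo-4-hydroxybenzaldehyde
Product: 2 2-bromo-4-(methoxymethoxy)benzaldehyde
Conditions: MOMCl, iPr2NEt, CH2Cl2, 0 °C to rt
Reagents that add atoms: chloromethyl methyl ether COCCl
Why: O-alkylation of the phenol (MOM protection); the acetal later directs the ortho-lithiation and prevents quinone methide formation at the para benzylic position.

Step 2
Reactants: 2 2-bromo-4-(methoxymethoxy)benzaldehyde
Product: 3 [2-bromo-4-(methoxymethoxy)phenyl]methanol
Conditions: NaBH4, MeOH, 0 °C
Reagents that add atoms: none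
Why: Chemoselective hydride reduction of the aldehyde; the aryl bromide and the MOM ether are inert to NaBH4.

Step 3
Reactants: 3 [2-bromo-4-(methoxymethoxy)phenyl]methanol
Product: 6 2-bromo-3-(hydroxymethyl)-6-(methoxymethoxy)benzaldehyde, via dilithio species 4 (not isolated), via lithium amino alkoxide 5 (not isolated)
Conditions: LiN(iPr)2 (2.4 equiv), THF, −78 °C; DMF, −78 to −20 °C; aq NH4Cl
Reagents that add atoms: N,N-dimethylformamide CN(C)C=O
Why: Directed ortho-metalation: after O–H deprotonation the amide base should remove the ring proton flanked by Br and OMOM (the doubly activated, most acidic site), and the aryllithium is formylated by DMF; −78 °C avoids aryne formation by loss of LiBr.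

Step 4
Reactants: 6 2-bromo-3-(hydroxymethyl)-6-(methoxymethoxy)benzaldehyde; 7 2-methylbut-3-yn-2-ol
Product: 8 3-(hydroxymethyl)-2-(3-hydroxy-3-methylbut-1-yn-1-yl)-6-(methoxymethoxy)benzaldehyde
Conditions: Pd(PPh3)2Cl2 (3 mol %), CuI (5 mol %), Et3N, THF, 60 °C
Reagents that add atoms: none
Why: Sonogashira coupling of an aryl bromide activated by the ortho formyl group; the slim alkyne tolerates the two ortho substituents and the free hydroxyl groups.

Step 5
Reactants: 8 3-(hydroxymethyl)-2-(3-hydroxy-3-methylbut-1-yn-1-yl)-6-(methoxymethoxy)benzaldehyde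
Product: 9 4-[2-formyl-6-{[(methoxycarbonyl)oxy]methyl}-3-(methoxymethoxy)phenyl]-2-methylbut-3-yn-2-yl methyl carbonate
Conditions: ClCO2Me (4 equiv), pyridine, DMAP (0.2 equiv), CH2Cl2, 0 °C to rt
Reagents that add atoms: methyl chloroformate COC(=O)Cl
Why: Acylation of both hydroxyl groups under nucleophilic catalysis; the tertiary propargylic carbonate is the leaving group for step 6 and the benzylic carbonate that for step 11.

Step 6
Reactants: 9 4-[2-formyl-6-{[(methoxycarbonyl)oxy]methyl}-3-(methoxymethoxy)phenyl]-2-methylbut-3-yn-2-yl methyl carbonate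
Product: 10 [3-formyl-4-(methoxymethoxy)-2-(3-methylbuta-1,2-dien-1-yl)phenyl]methyl methyl carbonate
Conditions: Pd2(dba)3·CHCl3 (2.5 mol %), PBu3 (5 mol %), HCO2H, Et3N, THF, 25 °C
Reagents that add atoms: none
Why: Palladium–formate hydrogenolysis of a propargylic carbonate: zerovalent palladium ionises the tertiary propargylic carbonate in an SN2′ sense to an allenylpalladium, and formate delivers hydride to the aryl-bearing carbon to give the 3,3-dimethylallene; the monocyclic benzylic carbonate needs heat and a chelating ligand to ionise and should survive at 25 °C.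

Step 7
Reactants: 11 3-bromo-2-hydroxy-5-methylbenzaldehyde
Product: 13 3-bromo-5-methylbenzene-1,2-diol, via aryl formate 12 (not isolated)
Conditions: 30 % H2O2, NaOH, H2O/THF, 0 °C to rt, argon; then dilute HCl
Reagents that add atoms: hydrogen peroxide OO
Why: Dakin oxidation: hydroperoxide adds to the aldehyde, the electron-rich aryl group migrates to oxygen and the formate is hydrolysed in the flask.

Step 8
Reactants: 14 3-methylbut-2-en-1-ol
Product: 16 [(2R)-3,3-dimethyloxiran-2-yl]methyl 4-methylbenzenesulfonate, via (R)-epoxy alcohol 15 (not isolated)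
Conditions: Ti(OiPr)4 (5 mol %), D-(−)-diethyl tartrate (6 mol %), t-BuOOH, 4 Å MS, CH2Cl2, −20 °C; P(OMe)3; then Et3N, DMAP (cat.), TsCl, −20 to 0 °C
Reagents that add atoms: tert-butyl hydroperoxide CC(C)(C)OO; 4-methylbenzenesulfonyl chloride Cc1ccc(cc1)S(=O)(=O)Cl
Why: Katsuki–Sharpless asymmetric epoxidation under reagent control (the D-tartrate titanium complex delivers oxygen to the face that gives the (R)-epoxy alcohol), followed by sulfonylation in the flask because the small epoxy alcohol is water-soluble and labile.

Step 9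
Reactants: 13 3-bromo-5-methylbenzene-1,2-diol; 16 [(2R)-3,3-dimethyloxiran-2-yl]methyl 4-methylbenzenesulfonate
Product: 18 2-[(2S)-8-bromo-6-methyl-2,3-dihydro-1,4-benzodioxin-2-yl]propan-2-ol, via epoxy ether phenol 17 (not isolated)
Conditions: NaH (2.2 equiv), DMF, 0 °C, argon; add 16, rt to 60 °C; aq NH4Cl
Reagents that add atoms: none
Why: Double Williamson-type etherification: the catechol dianion should react first through its more basic and less hindered oxide (meta to Br) at the primary tosylate, and the remaining oxide ortho to Br then opens the epoxide at the secondary carbon (6-exo-tet, SN2 with inversion, (R) to (S)); 7-endo attack at the tertiary carbon is disfavoured under basic conditions.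

Step 10
Reactants: 18 2-[(2S)-8-bromo-6-methyl-2,3-dihydro-1,4-benzodioxin-2-yl]propan-2-ol
Product: 19 2-[(2S)-6-methyl-8-(4,4,5,5-tetramethyl-1,3,2-dioxaborolan-2-yl)-2,3-dihydro-1,4-benzodioxin-2-yl]propan-2-ol
Conditions: B2pin2 (1.3 equiv), Pd(dppf)Cl2 (5 mol %), KOAc (3 equiv), 1,4-dioxane, 90 °C
Reagents that add atoms: bis(pinacolato)diboron CC1(C)OB(OC1(C)C)B1OC(C)(C)C(C)(C)O1
Why: Miyaura borylation of the aryl bromide; the free tertiary alcohol and the dioxane ethers are tolerated and the stereocentre is not involved.

Step 11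
Reactants: 10 [3-formyl-4-(methoxymethoxy)-2-(3-methylbuta-1,2-dien-1-yl)phenyl]methyl methyl carbonate; 19 2-[(2S)-6-methyl-8-(4,4,5,5-tetramethyl-1,3,2-dioxaborolan-2-yl)-2,3-dihydro-1,4-benzodioxin-2-yl]propan-2-ol
Product: 20 (3S)-3-[(3S)-3-(2-hydroxypropan-2-yl)-7-methyl-2,3-dihydro-1,4-benzodioxin-5-yl]-5-(methoxymethoxy)-2-(propan-2-ylidene)-2,3-dihydro-1H-indene-4-carbaldehyde
Conditions: CpPd(η3-C3H5) (5 mol %), SEGPHOS (6 mol %, the enantiomer that delivers (S)-C1), THF, 60 °C, slow addition of 19 (1.3 equiv), no added base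
Reagents that add atoms: none
Why: Proposed new method: zerovalent palladium ionises the benzylic carbonate of 10 (helped by the para OMOM group; CO2 is lost and methoxide stays on the metal), the benzylic carbon C3 then migrates to the sp-hybridised central allene carbon C2 through the C2=CMe2 π-bond that lies in the plane of ring A, which closes the five-membered ring (exo with respect to the C=CMe2 bond that is consumed) and leaves an η3-allylpalladium over C1–C2–CMe2; methoxide-promoted transmetalation with 19 and C–C reductive elimination at C1 should give 20. The closest known reaction types are the palladium-catalysed cyclisation–anion capture of allenes (carbopalladation at the central carbon, then Suzuki capture of the η3-allyl) and the base-free Suzuki coupling of benzylic carbonates; new are the benzylic initiator on an allene and ligand control of the aryl capture. The only new stereocentre, C1, is set in the reductive elimination: the two faces of the allyl unit interconvert through the η1 form at the CMe2 terminus (two identical methyl groups, so nothing is lost), and the chiral bisphosphine selects the face that leads to (S)-C1, with the (S) dioxane centre of 19 as a second, weaker control element. The step needs capture at C1 and not at CMe2 (secured by the secondary against the tertiary allyl terminus), insertion before direct benzyl–aryl coupling (secured by the intramolecular allene and slow addition of 19), and no β-hydride loss from the methyl groups (disfavoured in the η3 form and by fast transmetalation). The C1 epimer, if formed, is a diastereomer of 20 and should be separable by chromatography.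

Step 12
Reactants: 20 (3S)-3-[(3S)-3-(2-hydroxypropan-2-yl)-7-methyl-2,3-dihydro-1,4-benzodioxin-5-yl]-5-(methoxymethoxy)-2-(propan-2-ylidene)-2,3-dihydro-1H-indene-4-carbaldehyde
Product: 21 Diaporindene H, (3S)-5-hydroxy-3-[(3S)-3-(2-hydroxypropan-2-yl)-7-methyl-2,3-dihydro-1,4-benzodioxin-5-yl]-2-(propan-2-ylidene)-2,3-dihydro-1H-indene-4-carbaldehyde
Conditions: NaHSO4·SiO2 (moist), CH2Cl2, 25 °C, stopped at full conversion
Reagents that add atoms: none
Why: Acid-catalysed hydrolysis of the aryl MOM acetal, which is unusually labile ortho to a formyl group, on a mild heterogeneous acid chosen to avoid protonation of the tetrasubstituted alkene; no stereocentre is touched.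

**Compound list**
1 | 2-bromo-4-hydroxybenzaldehyde | O=Cc1ccc(O)cc1Br | starting material
2 | 2-bromo-4-(methoxymethoxy)benzaldehyde | COCOc1ccc(C=O)c(Br)c1 | intermediate
3 | [2-bromo-4-(methoxymethoxy)phenyl]methanol | COCOc1ccc(CO)c(Br)c1 | intermediate
4 | lithium [2-bromo-3-lithio-4-(methoxymethoxy)phenyl]methanolate (dilithio species, not isolated) | [Li]OCc1ccc(OCOC)c([Li])c1Br | intermediate
5 | lithium (dimethylamino)[2-bromo-3-(lithiooxymethyl)-6-(methoxymethoxy)phenyl]methanolate (not isolated) | [Li]OCc1ccc(OCOC)c(C(O[Li])N(C)C)c1Br | intermediate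
6 | 2-bromo-3-(hydroxymethyl)-6-(methoxymethoxy)benzaldehyde | O=Cc1c(Br)c(CO)ccc1OCOC | intermediate
7 | 2-methylbut-3-yn-2-ol | CC(C)(O)C#C | starting material
8 | 3-(hydroxymethyl)-2-(3-hydroxy-3-methylbut-1-yn-1-yl)-6-(methoxymethoxy)benzaldehyde | O=Cc1c(C#CC(C)(C)O)c(CO)ccc1OCOC | intermediate
9 | 4-[2-formyl-6-{[(methoxycarbonyl)oxy]methyl}-3-(methoxymethoxy)phenyl]-2-methylbut-3-yn-2-yl methyl carbonate | O=Cc1c(C#CC(C)(C)OC(=O)OC)c(COC(=O)OC)ccc1OCOC | intermediate
10 | [3-formyl-4-(methoxymethoxy)-2-(3-methylbuta-1,2-dien-1-yl)phenyl]methyl methyl carbonate | O=Cc1c(C=C=C(C)C)c(COC(=O)OC)ccc1OCOC | intermediate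
11 | 3-bromo-2-hydroxy-5-methylbenzaldehyde | Cc1cc(Br)c(O)c(C=O)c1 | starting material
12 | 3-bromo-2-hydroxy-5-methylphenyl formate (not isolated) | Cc1cc(Br)c(O)c(OC=O)c1 | intermediate
13 | 3-bromo-5-methylbenzene-1,2-diol | Cc1cc(O)c(O)c(Br)c1 | intermediate
14 | 3-methylbut-2-en-1-ol (prenol) | CC(C)=CCO | starting material
15 | [(2R)-3,3-dimethyloxiran-2-yl]methanol (not isolated) | CC1(C)O[C@@H]1CO | intermediate
16 | [(2R)-3,3-dimethyloxiran-2-yl]methyl 4-methylbenzenesulfonate | CC1(C)O[C@@H]1COS(=O)(=O)c1ccc(C)cc1 | intermediate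
17 | 2-bromo-6-{[(2R)-3,3-dimethyloxiran-2-yl]methoxy}-4-methylphenol (present as its sodium phenolate, not isolated) | Cc1cc(Br)c(O)c(OC[C@H]2OC2(C)C)c1 | intermediate
18 | 2-[(2S)-8-bromo-6-methyl-2,3-dihydro-1,4-benzodioxin-2-yl]propan-2-ol | Cc1cc(Br)c2O[C@H](C(C)(C)O)COc2c1 | intermediate
19 | 2-[(2S)-6-methyl-8-(4,4,5,5-tetramethyl-1,3,2-dioxaborolan-2-yl)-2,3-dihydro-1,4-benzodioxin-2-yl]propan-2-ol | Cc1cc(B2OC(C)(C)C(C)(C)O2)c2O[C@H](C(C)(C)O)COc2c1 | intermediate
20 | (3S)-3-[(3S)-3-(2-hydroxypropan-2-yl)-7-methyl-2,3-dihydro-1,4-benzodioxin-5-yl]-5-(methoxymethoxy)-2-(propan-2-ylidene)-2,3-dihydro-1H-indene-4-carbaldehyde | CC(C)=C1Cc2ccc(OCOC)c(C=O)c2[C@H]1c1cc(C)cc2c1O[C@H](C(C)(C)O)CO2 | intermediate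
21 | Diaporindene H | CC(C)=C1Cc2ccc(O)c(C=O)c2[C@H]1c1cc(C)cc2c1O[C@H](C(C)(C)O)CO2 | target

**Step count**
Total: 12 steps. Longest linear sequence: 8 steps (steps 1–6, 11, 12).

**Steps most likely to fail**

Step 11 (labelled step). What may go wrong: poor face selectivity in the aryl-transfer reductive elimination, or cross-coupling of the benzylpalladium with the boronate before the allene has inserted. The fallback reverses the order of the two bond formations and uses reaction types of known kind. It sets out from 9 and 19. Coupling of the tertiary propargylic carbonate of 9 with 19 under Pd(PPh3)4 in THF at 25 °C (SN2′ ionisation to an allenylpalladium, transmetalation, reductive elimination; the standard route from propargylic carbonates and organoborons to tetrasubstituted aryl allenes) should give [3-formyl-2-{1-[(3S)-3-(2-hydroxypropan-2-yl)-7-methyl-2,3-dihydro-1,4-benzodioxin-5-yl]-3-methylbuta-1,2-dien-1-yl}-4-(methoxymethoxy)phenyl]methyl methyl carbonate F1, with the benzylic carbonate untouched at this temperature. F1 is then cyclised reductively with Pd2(dba)3·CHCl3, PBu3 and HCO2H/Et3N in THF at 60 °C: the benzylic carbon inserts at the central allene carbon as in step 11, and formate transfers hydride to the more hindered diaryl terminus C1, the usual regiochemistry of palladium–formate reduction of η3-allyl units. Without ligand control both C1 epimers are expected, 20 and its (3R) epimer (3R)-3-[(3S)-3-(2-hydroxypropan-2-yl)-7-methyl-2,3-dihydro-1,4-benzodioxin-5-yl]-5-(methoxymethoxy)-2-(propan-2-ylidene)-2,3-dihydro-1H-indene-4-carbaldehyde F2. They are diastereomers because the dioxane centre is fixed, so chromatography should separate them. The route is rejoined at 20.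

Step 9. What may go wrong: scrambling of the two phenolic oxygens, that is, first alkylation through the oxide ortho to bromine, which would lead to the regioisomeric dioxane. The fallback differentiates the oxygens before the catechol stage. It sets out from 11. PMBCl and K2CO3 in DMF give 3-bromo-2-[(4-methoxyphenyl)methoxy]-5-methylbenzaldehyde F3. Baeyer–Villiger oxidation with m-CPBA in CH2Cl2 gives 3-bromo-2-[(4-methoxyphenyl)methoxy]-5-methylphenyl formate F4, and K2CO3 in MeOH gives 3-bromo-2-[(4-methoxyphenyl)methoxy]-5-methylphenol F5. Alkylation of the only free phenol with 16 (K2CO3, DMF, 50 °C) gives (2R)-2-({3-bromo-2-[(4-methoxyphenyl)methoxy]-5-methylphenoxy}methyl)-3,3-dimethyloxirane F6. DDQ in CH2Cl2/H2O removes the PMB group to give the free phenol 17, and K2CO3 in MeOH at 50 °C closes the dioxane as in step 9. The route is rejoined at 17 and 18.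

Step 12. What may go wrong: acid-promoted migration of the exocyclic double bond into the five-membered ring (indene formation with loss of the C1 configuration) during cleavage of the MOM ether. The fallback carries the phenol through the key step as a base-labile methyl carbonate. It sets out from 8, a stage without the sensitive alkene. NaHSO4·SiO2 in CH2Cl2 (or dilute HCl in MeOH) removes the MOM group to give 6-hydroxy-3-(hydroxymethyl)-2-(3-hydroxy-3-methylbut-1-yn-1-yl)benzaldehyde F7. ClCO2Me, pyridine and DMAP give 4-[2-formyl-6-{[(methoxycarbonyl)oxy]methyl}-3-[(methoxycarbonyl)oxy]phenyl]-2-methylbut-3-yn-2-yl methyl carbonate F8. The conditions of step 6 give {3-formyl-4-[(methoxycarbonyl)oxy]-2-(3-methylbuta-1,2-dien-1-yl)phenyl}methyl methyl carbonate F9. The conditions of step 11 with 19 give (3S)-4-formyl-3-[(3S)-3-(2-hydroxypropan-2-yl)-7-methyl-2,3-dihydro-1,4-benzodioxin-5-yl]-2-(propan-2-ylidene)-2,3-dihydro-1H-inden-5-yl methyl carbonate F10. K2CO3 in MeOH at 0 °C then frees the phenol without acid. The route is rejoined at 21.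

**Further compounds**
F1 | step 11 | [3-formyl-2-{1-[(3S)-3-(2-hydroxypropan-2-yl)-7-methyl-2,3-dihydro-1,4-benzodioxin-5-yl]-3-methylbuta-1,2-dien-1-yl}-4-(methoxymethoxy)phenyl]methyl methyl carbonate | COCOc1ccc(COC(=O)OC)c(C(=C=C(C)C)c2cc(C)cc3c2O[C@H](C(C)(C)O)CO3)c1C=O
F2 | step 11 | (3R)-3-[(3S)-3-(2-hydroxypropan-2-yl)-7-methyl-2,3-dihydro-1,4-benzodioxin-5-yl]-5-(methoxymethoxy)-2-(propan-2-ylidene)-2,3-dihydro-1H-indene-4-carbaldehyde | CC(C)=C1Cc2ccc(OCOC)c(C=O)c2[C@@H]1c1cc(C)cc2c1O[C@H](C(C)(C)O)CO2
F3 | step 9 | 3-bromo-2-[(4-methoxyphenyl)methoxy]-5-methylbenzaldehyde | Cc1cc(Br)c(OCc2ccc(OC)cc2)c(C=O)c1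
F4 | step 9 | 3-bromo-2-[(4-methoxyphenyl)methoxy]-5-methylphenyl formate | Cc1cc(Br)c(OCc2ccc(OC)cc2)c(OC=O)c1
F5 | step 9 | 3-bromo-2-[(4-methoxyphenyl)methoxy]-5-methylphenol | Cc1cc(Br)c(OCc2ccc(OC)cc2)c(O)c1
F6 | step 9 | (2R)-2-({3-bromo-2-[(4-methoxyphenyl)methoxy]-5-methylphenoxy}methyl)-3,3-dimethyloxirane | Cc1cc(Br)c(OCc2ccc(OC)cc2)c(OC[C@H]2OC2(C)C)c1
F7 | step 12 | 6-hydroxy-3-(hydroxymethyl)-2-(3-hydroxy-3-methylbut-1-yn-1-yl)benzaldehyde | O=Cc1c(C#CC(C)(C)O)c(CO)ccc1O
F8 | step 12 | 4-[2-formyl-6-{[(methoxycarbonyl)oxy]methyl}-3-[(methoxycarbonyl)oxy]phenyl]-2-methylbut-3-yn-2-yl methyl carbonate | O=Cc1c(C#CC(C)(C)OC(=O)OC)c(COC(=O)OC)ccc1OC(=O)OC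
F9 | step 12 | {3-formyl-4-[(methoxycarbonyl)oxy]-2-(3-methylbuta-1,2-dien-1-yl)phenyl}methyl methyl carbonate | O=Cc1c(C=C=C(C)C)c(COC(=O)OC)ccc1OC(=O)OC
F10 | step 12 | (3S)-4-formyl-3-[(3S)-3-(2-hydroxypropan-2-yl)-7-methyl-2,3-dihydro-1,4-benzodioxin-5-yl]-2-(propan-2-ylidene)-2,3-dihydro-1H-inden-5-yl methyl carbonate | CC(C)=C1Cc2ccc(OC(=O)OC)c(C=O)c2[C@H]1c1cc(C)cc2c1O[C@H](C(C)(C)O)CO2
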